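The earlier runs and the new flask were computed on assumed constants; the scatter is artificial.

The reading at 15 h has to be placed on the ladder of times that the two earlier runs show.

| setting | Saturday's | Wednesday's | alder | birch |
|---|---|---|---|---|
| starting complex | 0.057 M | 0.057 M | 0.057 M | 0.057 M |
| incoming ligand | 1.5 equiv | 4.4 equiv | 5.00 equiv | 2.00 equiv |
| leaving ligand | 1 equiv | 1 equiv | 1.00 equiv | 1.00 equiv |
| remark | run made earlier | run made earlier |  |  |
| time |  |  | 15 h | 15 h |

- Saturday's (time / h: complex with two exchanged / %): 0.833: 8.9; 2.00: 14.1; 5.00: 13.3; 10.0: 11.6
- Wednesday's (time / h: complex with two exchanged / %): 0.833: 35.6; 2.00: 45.2; 5.00: 45.0; 10.0: 41.9

(readings scatter by 0.5 percentage points)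

- a species is counted by the starting complex in it: one side product B counts as two
- steps thought possible: starting complex + incoming ligand <-> leaving ligand + complex with one exchanged; complex with one exchanged + incoming ligand <-> leaving ligand + complex with two exchanged; complex with one exchanged -> side product A; starting complex + complex with two exchanged -> side product B; starting complex <-> dormant form

- which of the two there is more of at the end, alder (side product A / complex with two exchanged)
- which of the two there is more of at the end, birch (side product A / complex with two exchanged)
- complex with two exchanged at the end, in percent of the starting complex charged, alder
- complex with two exchanged at the end, in percent of the starting complex charged, birch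

The first rung is the exchange. In Wednesday's run complex with two exchanged reads 45.2% at 2.00 h and 45.0% at 5.00 h, no change within the scatter of 0.5 percentage points, and Saturday's run has stopped rising by then too.

The next rung is a slow fall. I carry one quantity from it, the leak: the fraction lost per hour once the rise has stopped, a pseudo-first-order rate, got as the logarithm of the ratio of the last two readings over the time between them. Saturday's leak is 0.0274 /h, and Wednesday's is 0.0143 /h. Saturday's figure is rough, since it rests on a drop of 1.7 points. Its time, 36.5 h, is longer than 15 h, so at the reading the fall is still a correction to the plateau.

I assume that on this rung the two exchanged complexes keep their ratio, so that their common pool, counted from the full charge, leaks at the same rate and the loss becomes side products. Carrying each run's last reading on to 15 h and drawing a straight line in equivalents, my own reckoning gives complex with two exchanged at 45.0% in alder and 15.1% in birch.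

The loss is 19.3% in alder with Wednesday's leak, less than 45.0%. In birch, with Saturday's leak, it is 33.7%, and side product A leads there if it takes 44.8% of that loss, which I expect.

The forecast gives 44% and 18%, with complex with two exchanged ahead in alder and complex with two exchanged ahead in birch, where it puts side product A near 10 to 13%: “That is below the two-exchanged complex, though less securely than in alder.” On birch my reckoning differs from it.

Alder gives 42.8% of complex with two exchanged against 19.8% of side product A. Birch gives 16.8% against 26.8%, so side product A is the larger there.

    starting complex + incoming ligand ⇌ leaving ligand + complex with one exchanged (K = 43.6, k = 10.2 /M/h)
    complex with one exchanged + incoming ligand ⇌ leaving ligand + complex with two exchanged (K = 0.817, k = 9.77 /M/h)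
    complex with one exchanged → side product A (k = 0.0336 /h)
    starting complex + complex with two exchanged → side product B (k = 1.03 /M/h)
    starting complex ⇌ dormant form (K = 0.226, k = 0.291 /h)

Saturday's leak keeps 66.3% of the charge in birch's exchanged pool at 15 h, and the flask holds 66.7% there. Left until 2.5 d, the same birch flask should keep 19.3% by that leak. It holds 16.5% of complex with one exchanged and 6.33% of complex with two exchanged, together 22.8%, while side product A has reached 72.2%.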